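**Retrosynthetic overview**

1. Target 21 comes from its tri-O-benzyl ether 20 by hydrogenolysis.
2. The pyranone of 20 is closed last by joining benzofuran C3 to the pyranone carbonyl carbon (chromone C4). The strategy rests on C3 being the β-carbon of the O1–C2(OAr)=C3 ketene-acetal unit of the furan ring and the atom that carries the ring A carbonyl, so acid 18 is the precursor.
3. Acid 18 comes from 2-bromobenzofuran 14 and salicylate 16 by copper-catalysed C2–O coupling and saponification.
4. Bromide 14 comes from dihydrobenzofuranol 10 by ortho-formylation, dibromo-olefination, copper-catalysed furan closure and O-benzylation.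
5. Phenol 10 comes from 2-prenylresorcinol by Shi epoxidation and 5-exo epoxide opening. Ring order: dihydrofuran, then furan, then pyranone.

Key step: step 14

Remark: the furan is closed under basic copper catalysis from a gem-dibromo-olefin because hot acid would dehydrate the tertiary carbinol, and methyl 2,4,6-trihydroxybenzoate is taken as the commercial form of the phloroglucinol carboxylate. In the tricyclic names, O1/C2/C3 are the aromatic furan and O6/C7/C8 the dihydrofuran of benzo[1,2-b:3,4-b']difuran.

**Route**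

Step 1
Reactants: 1 resorcinol
Product: 2 1,3-bis(methoxymethoxy)benzene
Conditions: NaH, MOMCl, DMF, 0 °C to rt
Reagents that add atoms: chloromethyl methyl ether, COCCl
Why: Williamson O-alkylation of the bis-phenoxide with the hard α-chloro ether should give the bis-MOM ether, whose two acetal oxygens serve as ortho-directing groups in step 2.

Step 2
Reactants: 2 1,3-bis(methoxymethoxy)benzene; 3 prenyl bromide
Product: 5 1,3-bis(methoxymethoxy)-2-(3-methylbut-2-en-1-yl)benzene, via 2-lithio-1,3-bis(methoxymethoxy)benzene 4 (not isolated)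
Conditions: n-BuLi, THF, 0 °C to rt; then CuI (10 mol %), prenyl bromide, −78 °C to rt
Reagents that add atoms: n-butyllithium, [Li]CCCC (its lithium appears only in intermediate 4)
Why: Directed ortho-metalation places lithium at C2 between the two OMOM groups, and copper-catalysed SN2 allylation with prenyl bromide should give the linear prenyl arene.

Step 3
Reactants: 5 1,3-bis(methoxymethoxy)-2-(3-methylbut-2-en-1-yl)benzene
Product: 6 2-(3-methylbut-2-en-1-yl)benzene-1,3-diol (2-prenylresorcinol)
Conditions: HCl (3 M aq., catalytic amount), MeOH, 40 °C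
Reagents that add atoms: none
Why: Acid-catalysed acetal exchange with methanol removes both MOM groups under conditions mild enough not to cyclize the ortho-prenylphenol to a chroman.

Step 4
Reactants: 6 2-(3-methylbut-2-en-1-yl)benzene-1,3-diol
Product: 7 1,3-bis(tert-butyldimethylsilyloxy)-2-(3-methylbut-2-en-1-yl)benzene
Conditions: TBSCl, imidazole, DMF, rt
Reagents that add atoms: tert-butyldimethylsilyl chloride, CC(C)(C)[Si](C)(C)Cl
Why: Imidazole-mediated silylation masks both phenols against oxidation by the dioxirane at pH 10 and allows their later release by fluoride.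

Step 5
Reactants: 7 1,3-bis(tert-butyldimethylsilyloxy)-2-(3-methylbut-2-en-1-yl)benzene
Product: 8 (R)-3-[2,6-bis(tert-butyldimethylsilyloxy)benzyl]-2,2-dimethyloxirane
Conditions: D-fructose-derived Shi ketone (1,2:4,5-di-O-isopropylidene-β-D-erythro-2,3-hexodiulo-2,6-pyranose, 30 mol %), Oxone (2KHSO5·KHSO4·K2SO4), K2CO3, Bu4NHSO4, Na2B4O7/Na2EDTA buffer, MeCN–CH2(OMe)2–H2O, 0 °C
Reagents that add atoms: potassium peroxymonosulfate (active part of Oxone), [K+].[O-]S(=O)(=O)OO
Why: Shi asymmetric epoxidation: the chiral dioxirane should attack the trisubstituted olefin through the spiro transition state on the face that gives the (R)-epoxide, the same sense that leads to (R,R)-epoxides from trans-olefins, and this sets the absolute configuration of the route.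

Step 6
Reactants: 8 (R)-3-[2,6-bis(tert-butyldimethylsilyloxy)benzyl]-2,2-dimethyloxirane
Product: 10 (S)-2-(2-hydroxypropan-2-yl)-2,3-dihydrobenzofuran-4-ol, via desilylated epoxy diphenol 9 (not isolated)
Conditions: Bu4NF, THF, 0 °C to rt; aqueous work-up
Reagents that add atoms: none
Why: Fluoride desilylation frees a phenoxide that opens the epoxide at its secondary carbon by 5-exo-tet SN2 attack with inversion, so the (R)-epoxide should give the (S)-dihydrobenzofuran; the two phenols are equivalent, so no regiochemical question arises.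

Step 7
Reactants: 10 (S)-2-(2-hydroxypropan-2-yl)-2,3-dihydrobenzofuran-4-ol
Product: 11 (S)-4-hydroxy-2-(2-hydroxypropan-2-yl)-2,3-dihydrobenzofuran-5-carbaldehyde
Conditions: MgCl2 (anhydrous), Et3N, paraformaldehyde, MeCN, reflux; dilute HCl work-up
Reagents that add atoms: formaldehyde (as paraformaldehyde), C=O
Why: Magnesium-mediated ortho-formylation (Casnati–Skattebøl) delivers formaldehyde from the magnesium phenoxide to C5, the only free ortho position, and a second formaldehyde oxidizes the benzylic alkoxide to the aldehyde by hydride transfer.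

Step 8
Reactants: 11 (S)-4-hydroxy-2-(2-hydroxypropan-2-yl)-2,3-dihydrobenzofuran-5-carbaldehyde
Product: 12 (S)-5-(2,2-dibromovinyl)-2-(2-hydroxypropan-2-yl)-2,3-dihydrobenzofuran-4-ol
Conditions: CBr4, PPh3, Et3N, CH2Cl2, 0 °C
Reagents that add atoms: carbon tetrabromide, BrC(Br)(Br)Br
Why: Ramirez dibromo-olefination (first stage of the Corey–Fuchs sequence) by Ph3P=CBr2 converts the aldehyde quickly at 0 °C, while Et3N keeps the phenol from quenching the ylide and the hindered tertiary alcohol should be too slow to be activated.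

Step 9
Reactants: 12 (S)-5-(2,2-dibromovinyl)-2-(2-hydroxypropan-2-yl)-2,3-dihydrobenzofuran-4-ol
Product: 13 2-[(7S)-2-bromo-7,8-dihydrobenzo[1,2-b:3,4-b']difuran-7-yl]propan-2-ol
Conditions: CuI (5 mol %), K3PO4, THF, 80 °C
Reagents that add atoms: none
Why: Copper-catalysed intramolecular Ullmann-type C–O coupling of the phenoxide with the cis C–Br bond of the gem-dibromo-olefin closes the furan and leaves the second bromine at C2, a known entry to 2-bromobenzofurans.

Step 10
Reactants: 13 2-[(7S)-2-bromo-7,8-dihydrobenzo[1,2-b:3,4-b']difuran-7-yl]propan-2-ol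
Product: 14 (7S)-7-[2-(benzyloxy)propan-2-yl]-2-bromo-7,8-dihydrobenzo[1,2-b:3,4-b']difuran
Conditions: NaH, BnBr, Bu4NI (cat.), DMF, 0 °C to rt
Reagents that add atoms: benzyl bromide, BrCc1ccccc1
Why: Williamson etherification of the tertiary alkoxide under iodide catalysis, with no phenol left to compete, protects the carbinol for the acylation step.

Step 11
Reactants: 15 methyl 2,4,6-trihydroxybenzoate
Product: 16 methyl 2,4-bis(benzyloxy)-6-hydroxybenzoate
Conditions: BnBr (2.05 equiv), K2CO3, acetone, reflux
Reagents that add atoms: benzyl bromide, BrCc1ccccc1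
Why: Selective Williamson benzylation alkylates the para hydroxyl and one ortho hydroxyl, while the last ortho hydroxyl stays chelated to the ester carbonyl and should remain free.

Step 12
Reactants: 14 (7S)-7-[2-(benzyloxy)propan-2-yl]-2-bromo-7,8-dihydrobenzo[1,2-b:3,4-b']difuran; 16 methyl 2,4-bis(benzyloxy)-6-hydroxybenzoate
Product: 17 methyl 2,4-bis(benzyloxy)-6-({(7S)-7-[2-(benzyloxy)propan-2-yl]-7,8-dihydrobenzo[1,2-b:3,4-b']difuran-2-yl}oxy)benzoate
Conditions: CuI (20 mol %), picolinic acid (40 mol %), K3PO4, DMSO, 90 °C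
Reagents that add atoms: none
Why: Ullmann-type diaryl ether synthesis: the copper/picolinate catalyst, suited to hindered phenols and heteroaryl bromides, should couple the salicylate phenoxide with the furan C2–Br bond.

Step 13
Reactants: 17 methyl 2,4-bis(benzyloxy)-6-({(7S)-7-[2-(benzyloxy)propan-2-yl]-7,8-dihydrobenzo[1,2-b:3,4-b']difuran-2-yl}oxy)benzoate
Product: 18 2,4-bis(benzyloxy)-6-({(7S)-7-[2-(benzyloxy)propan-2-yl]-7,8-dihydrobenzo[1,2-b:3,4-b']difuran-2-yl}oxy)benzoic acid
Conditions: KOH, THF–MeOH–H2O, 65 °C; then cold dilute HCl to pH 4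
Reagents that add atoms: potassium hydroxide, [K+].[OH-]
Why: Saponification of the hindered ester by excess hydroxide is safe because the heteroaryl ether is base-stable, and liberation of the acid cold at pH 4 avoids hydrolysis of the 2-aryloxyfuran and protodecarboxylation.

Step 14
Reactants: 18 2,4-bis(benzyloxy)-6-({(7S)-7-[2-(benzyloxy)propan-2-yl]-7,8-dihydrobenzo[1,2-b:3,4-b']difuran-2-yl}oxy)benzoic acid
Product: 20 tri-O-benzyl ether of the target, via aroyl trifluoroacetate mixed anhydride 19 (not isolated)
Conditions: (CF3CO)2O (1.3 equiv), CH2Cl2 (anhydrous), 0 °C to rt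
Reagents that add atoms: trifluoroacetic anhydride, O=C(OC(=O)C(F)(F)F)C(F)(F)F (its atoms appear only in intermediate 19)
Why: The anhydride converts the acid into aroyl trifluoroacetate 19, which ionizes, or reacts as a tight ion pair, to a 2,4,6-trioxygenated aroyl cation held over the furan by the diaryl ether oxygen; C3, the nucleophilic β-carbon of the O1–C2(OAr)=C3 ketene-acetal unit, attacks it and loss of the C3 proton restores the furan. This is an intramolecular Friedel–Crafts acylation of the kind that closes xanthones from 2-aryloxybenzoic acids, and it matches the known C3 acylation of 2-substituted benzofurans. The pyranone closes as a six-membered ring, exo with respect to the acyl C=O (6-exo-trig on the mixed anhydride) and endo with respect to the C2=C3 bond. No stereocenter is formed, and the existing one is remote, not enolizable and should be untouched. The step needs site selectivity, which the substrate secures because C3 is the only carbon that reaches the acyl carbon through a six-membered transition state and is far more nucleophilic than any benzene position; chemoselectivity rests on the benzyl ether, which keeps the tertiary carbinol from ionizing or being acylated, and on anhydrous, near-stoichiometric activation at 0 °C, which should keep the acid-labile 2-aryloxyfuran from hydrolysis and from trifluoroacetylation.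

Step 15
Reactants: 20 tri-O-benzyl ether of the target
Product: 21 target, 1,3-dihydroxybenzofuro[2,3-b]chromen-11-one with a (2S)-2-(2-hydroxypropan-2-yl)-2,3-dihydrofuran fused at C7–C8 (CH2 on C7, O on C8)
Conditions: H2 (1 atm), Pd(OH)2/C, EtOAc–MeOH, rt
Reagents that add atoms: none
Why: Catalytic hydrogenolysis should cleave the two aryl benzyl ethers and the tertiary alkyl benzyl ether, while the fully substituted furochromone double bond and the non-benzylic C–O bonds of the dihydrofuran are not reduced.

**Compound list**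

1 | resorcinol | Oc1cccc(O)c1 | starting material
2 | 1,3-bis(methoxymethoxy)benzene | COCOc1cccc(OCOC)c1 | intermediate
3 | prenyl bromide (1-bromo-3-methylbut-2-ene) | CC(C)=CCBr | starting material
4 | 2-lithio-1,3-bis(methoxymethoxy)benzene (formed in the flask) | COCOc1cccc(OCOC)c1[Li] | intermediate
5 | 1,3-bis(methoxymethoxy)-2-(3-methylbut-2-en-1-yl)benzene | COCOc1cccc(OCOC)c1CC=C(C)C | intermediate
6 | 2-(3-methylbut-2-en-1-yl)benzene-1,3-diol | CC(C)=CCc1c(O)cccc1O | intermediate
7 | 1,3-bis(tert-butyldimethylsilyloxy)-2-(3-methylbut-2-en-1-yl)benzene | CC(C)=CCc1c(O[Si](C)(C)C(C)(C)C)cccc1O[Si](C)(C)C(C)(C)C | intermediate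
8 | (R)-3-[2,6-bis(tert-butyldimethylsilyloxy)benzyl]-2,2-dimethyloxirane | CC1(C)O[C@@H]1Cc1c(O[Si](C)(C)C(C)(C)C)cccc1O[Si](C)(C)C(C)(C)C | intermediate
9 | 2-{[(2R)-3,3-dimethyloxiran-2-yl]methyl}benzene-1,3-diol (formed in the flask) | CC1(C)O[C@@H]1Cc1c(O)cccc1O | intermediate
10 | (S)-2-(2-hydroxypropan-2-yl)-2,3-dihydrobenzofuran-4-ol | CC(C)(O)[C@@H]1Cc2c(O)cccc2O1 | intermediate
11 | (S)-4-hydroxy-2-(2-hydroxypropan-2-yl)-2,3-dihydrobenzofuran-5-carbaldehyde | CC(C)(O)[C@@H]1Cc2c(O)c(C=O)ccc2O1 | intermediate
12 | (S)-5-(2,2-dibromovinyl)-2-(2-hydroxypropan-2-yl)-2,3-dihydrobenzofuran-4-ol | CC(C)(O)[C@@H]1Cc2c(O)c(C=C(Br)Br)ccc2O1 | intermediate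
13 | 2-[(7S)-2-bromo-7,8-dihydrobenzo[1,2-b:3,4-b']difuran-7-yl]propan-2-ol (2-bromobenzofuran with the dihydrofuran fused at benzofuran C6–C7, O on C6) | CC(C)(O)[C@@H]1Cc2c(ccc3cc(Br)oc23)O1 | intermediate
14 | (7S)-7-[2-(benzyloxy)propan-2-yl]-2-bromo-7,8-dihydrobenzo[1,2-b:3,4-b']difuran | CC(C)(OCc1ccccc1)[C@@H]1Cc2c(ccc3cc(Br)oc23)O1 | intermediate
15 | methyl 2,4,6-trihydroxybenzoate | COC(=O)c1c(O)cc(O)cc1O | starting material
16 | methyl 2,4-bis(benzyloxy)-6-hydroxybenzoate | COC(=O)c1c(O)cc(OCc2ccccc2)cc1OCc1ccccc1 | intermediate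
17 | methyl 2,4-bis(benzyloxy)-6-({(7S)-7-[2-(benzyloxy)propan-2-yl]-7,8-dihydrobenzo[1,2-b:3,4-b']difuran-2-yl}oxy)benzoate | CC(C)(OCc1ccccc1)[C@@H]1Cc2c(ccc3cc(Oc4cc(OCc5ccccc5)cc(OCc5ccccc5)c4C(=O)OC)oc23)O1 | intermediate
18 | 2,4-bis(benzyloxy)-6-({(7S)-7-[2-(benzyloxy)propan-2-yl]-7,8-dihydrobenzo[1,2-b:3,4-b']difuran-2-yl}oxy)benzoic acid | CC(C)(OCc1ccccc1)[C@@H]1Cc2c(ccc3cc(Oc4cc(OCc5ccccc5)cc(OCc5ccccc5)c4C(=O)O)oc23)O1 | intermediate
19 | mixed anhydride of acid 18 and trifluoroacetic acid (formed in the flask) | CC(C)(OCc1ccccc1)[C@@H]1Cc2c(ccc3cc(Oc4cc(OCc5ccccc5)cc(OCc5ccccc5)c4C(=O)OC(=O)C(F)(F)F)oc23)O1 | intermediate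
20 | tri-O-benzyl ether of the target: 1,3-bis(benzyloxy)benzofuro[2,3-b]chromen-11-one with a (2S)-2-[2-(benzyloxy)propan-2-yl]-2,3-dihydrofuran fused at C7–C8 | CC(C)(OCc1ccccc1)[C@@H]1Cc2c(ccc3c2oc2oc4cc(OCc5ccccc5)cc(OCc5ccccc5)c4c(=O)c23)O1 | intermediate
21 | target: 1,3-dihydroxybenzofuro[2,3-b]chromen-11-one with a (2S)-2-(2-hydroxypropan-2-yl)-2,3-dihydrofuran fused at C7–C8 | CC(C)(O)[C@@H]1Cc2c(ccc3c2oc2oc4cc(O)cc(O)c4c(=O)c23)O1 | target

**Step count**

Total steps: 15. Longest linear sequence: 14 (steps 1–10 and 12–15; step 11 prepares the salicylate fragment).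

**Steps most likely to fail**

Step 12 (copper-catalysed C–O coupling). The ester-chelated, ortho-substituted phenoxide may form the C–O bond too slowly, so that protodebromination and homocoupling consume bromide 14. The fallback reverses the polarity of the coupling (Chan–Lam–Evans). Setting out from 14, bromine–lithium exchange (n-BuLi, THF, −78 °C), borylation with B(OiPr)3 and mild aqueous hydrolysis should give {(7S)-7-[2-(benzyloxy)propan-2-yl]-7,8-dihydrobenzo[1,2-b:3,4-b']difuran-2-yl}boronic acid F1. Oxidative coupling of this acid with phenol 16 (Cu(OAc)2, pyridine, 4 Å molecular sieves, air, CH2Cl2, rt) comes back to the route at ester 17.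

Step 14 (key cycloacylation). The liberated acid may protonate the ketene-acetal-like furan, leading to cleavage of the C2–OAr bond on work-up; excess anhydride may trifluoroacetylate C3; or the electron-rich acid may protodecarboxylate before it cyclizes. The fallback closes the same bond by an anionic Parham cycloacylation instead of a cationic one. Setting out from ester 17, bromination at the furan β-carbon with N-bromosuccinimide (MeCN, −20 °C, 1.0 equiv) should give methyl 2,4-bis(benzyloxy)-6-({(7S)-7-[2-(benzyloxy)propan-2-yl]-3-bromo-7,8-dihydrobenzo[1,2-b:3,4-b']difuran-2-yl}oxy)benzoate F2. Bromine–lithium exchange (n-BuLi, THF, −100 °C) then lets the C3 carbanion attack the neighbouring ester and expel methoxide, coming back to the route at 20 without passing through acid 18.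

Step 8 (dibromo-olefination with free hydroxyl groups). The bromophosphonium species formed beside the ylide may activate the free tertiary alcohol or the phenol, causing dehydration or bromide substitution, and the phenol may quench the ylide. The fallback is an alkyne route without phosphonium reagents. Setting out from aldehyde 11, Seyferth–Gilbert homologation with the Ohira–Bestmann reagent (K2CO3, MeOH, rt) should give (S)-5-ethynyl-2-(2-hydroxypropan-2-yl)-2,3-dihydrobenzofuran-4-ol F3. Base-mediated 5-endo-dig cycloisomerization (Cs2CO3, DMF, 60 °C) should give 2-[(7S)-7,8-dihydrobenzo[1,2-b:3,4-b']difuran-7-yl]propan-2-ol F4, and benzylation (NaH, BnBr, DMF) gives (7S)-7-[2-(benzyloxy)propan-2-yl]-7,8-dihydrobenzo[1,2-b:3,4-b']difuran F5. C2 lithiation (n-BuLi, THF, −78 °C) and bromination with BrCCl2CCl2Br comes back to the route at bromide 14.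

**Further compounds**

F1 | step 12 | {(7S)-7-[2-(benzyloxy)propan-2-yl]-7,8-dihydrobenzo[1,2-b:3,4-b']difuran-2-yl}boronic acid | CC(C)(OCc1ccccc1)[C@@H]1Cc2c(ccc3cc(B(O)O)oc23)O1
F2 | step 14 | methyl 2,4-bis(benzyloxy)-6-({(7S)-7-[2-(benzyloxy)propan-2-yl]-3-bromo-7,8-dihydrobenzo[1,2-b:3,4-b']difuran-2-yl}oxy)benzoate | CC(C)(OCc1ccccc1)[C@@H]1Cc2c(ccc3c(Br)c(Oc4cc(OCc5ccccc5)cc(OCc5ccccc5)c4C(=O)OC)oc23)O1
F3 | step 8 | (S)-5-ethynyl-2-(2-hydroxypropan-2-yl)-2,3-dihydrobenzofuran-4-ol | CC(C)(O)[C@@H]1Cc2c(O)c(C#C)ccc2O1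
F4 | step 8 | 2-[(7S)-7,8-dihydrobenzo[1,2-b:3,4-b']difuran-7-yl]propan-2-ol | CC(C)(O)[C@@H]1Cc2c(ccc3ccoc23)O1
F5 | step 8 | (7S)-7-[2-(benzyloxy)propan-2-yl]-7,8-dihydrobenzo[1,2-b:3,4-b']difuran | CC(C)(OCc1ccccc1)[C@@H]1Cc2c(ccc3ccoc23)O1
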